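**Plan**

- Numbering: C1 is the carbinol carbon on the 3,4-dimethoxyphenyl ring, C2 the adjacent stereocentre, C3 its CH2, C4=C5 the alkene, with C5 on the 4-methoxyphenyl ring.
- Retrosynthetic cuts, in order: the primary O–acyl ester bond (giving core alcohol 15 and Z acid 22), then the C5–aryl bond, then the C1–C2 aldol bond and the imide N–acyl bond.
- Enabling feature: C4=C5 is an E-1,2-disubstituted alkene whose C5 carries the 4-methoxyphenyl ring and lies three atoms from C2, so a propargyl group on C2 is a latent cinnamyl arm that only needs H on C4 and the aryl ring on C5.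
- Forward order: auxiliary acylation, aldol (C1–C2), reductive auxiliary removal, bis-silylation, alkyne hydrozirconation and zinc/palladium arylation (C5–aryl), primary desilylation, esterification, global desilylation. Both arene rings are bought and no ring is formed.
- Stereochemistry: C1 (S) and C2 (R) come from one Evans syn aldol under the (S)-4-benzyl auxiliary. The E alkene comes from syn Zr–H addition and stereoretentive coupling. The Z enoate comes from crotonaldehyde via a Z α-iodoenal, carried through I/Li exchange and carboxylation with retention.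

Key step: step 5

Remark: TBS = tert-butyldimethylsilyl. The (S)-auxiliary is taken to give the (2S,3S) syn aldol adduct, which becomes the (1S,2R) diol once the acyl carbon is reduced (priority change at C2 only, no change in spatial arrangement).

**Route**

Step 1
Reactants: 1 pent-4-ynoic acid; 2 (S)-4-benzyloxazolidin-2-one
Product: 4 (S)-4-benzyl-3-(pent-4-ynoyl)oxazolidin-2-one, via pivalic mixed anhydride 3 (not isolated)
Conditions: PivCl, Et3N, THF, −20 °C; then LiCl, 2, −20 °C → rt
Reagents that add atoms: none
Why: N-acylation of the oxazolidinone through a pivalic mixed anhydride with LiCl/Et3N activation is a standard one-pot imide synthesis that needs no strong base and so leaves the acidic alkyne C–H untouched.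

Step 2
Reactants: 4 (S)-4-benzyl-3-(pent-4-ynoyl)oxazolidin-2-one; 5 veratraldehyde (3,4-dimethoxybenzaldehyde)
Product: 8 (S)-4-benzyl-3-{(2S)-2-[(S)-(3,4-dimethoxyphenyl)(hydroxy)methyl]pent-4-ynoyl}oxazolidin-2-one, via dibutylboron Z-enolate 6 (not isolated), via dibutylboron aldolate 7 (not isolated)
Conditions: Bu2BOTf, iPr2NEt, CH2Cl2, −78 → 0 °C; 5, −78 → 0 °C; pH 7 buffer, MeOH, 30% H2O2, 0 °C
Reagents that add atoms: none
Why: Evans syn aldol, in which soft enolisation gives the Z boron enolate and this adds to the aldehyde through a closed Zimmerman–Traxler chair on the face away from the benzyl group of the dipole-opposed auxiliary, so both new stereocentres (2S and carbinol S) are set by the auxiliary.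

Step 3
Reactants: 8 syn aldol adduct
Product: 9 (1S,2R)-1-(3,4-dimethoxyphenyl)-2-(prop-2-yn-1-yl)propane-1,3-diol
Conditions: LiBH4, MeOH (1 equiv), THF, 0 °C
Reagents that add atoms: none
Why: Reductive cleavage of the N-acyl oxazolidinone by LiBH4 is a standard auxiliary removal that should reduce only the exocyclic imide carbonyl to CH2OH, leave the alkyne alone and not touch either stereocentre.

Step 4
Reactants: 9 (1S,2R)-1-(3,4-dimethoxyphenyl)-2-(prop-2-yn-1-yl)propane-1,3-diol
Product: 10 (1S,2R)-1,3-bis(tert-butyldimethylsilyloxy)-1-(3,4-dimethoxyphenyl)-2-(prop-2-yn-1-yl)propane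
Conditions: TBSOTf (2.5 equiv), 2,6-lutidine, CH2Cl2, −78 → 0 °C
Reagents that add atoms: tert-butyldimethylsilyl triflate, CC(C)(C)[Si](C)(C)OS(=O)(=O)C(F)(F)F
Why: Silylation with the silyl triflate and a hindered pyridine base should cap both the primary and the hindered benzylic secondary hydroxyl at low temperature, removing every protic group before the hydride step.

Step 5
Reactants: 10 bis-TBS alkyne; 11 4-iodoanisole
Product: 14 (1S,2R,4E)-1-(tert-butyldimethylsilyloxy)-2-[(tert-butyldimethylsilyloxy)methyl]-1-(3,4-dimethoxyphenyl)-5-(4-methoxyphenyl)pent-4-ene, via E-alkenylzirconocene chloride 12 (not isolated), via E-alkenylzinc chloride 13 (not isolated)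
Conditions: Cp2Zr(H)Cl (1.3 equiv), THF, rt, dark; ZnCl2 (1.5 equiv, THF), 0 °C; 11, Pd(PPh3)4 (5 mol %), rt → 40 °C
Reagents that add atoms: none
Why: Cp2Zr(H)Cl adds its Zr–H bond across the terminal alkyne of 10 in a concerted syn fashion, placing zirconium on the unhindered terminal carbon C5 and hydrogen on C4 to give 12. ZnCl2 then takes over the alkenyl group with retention (13), zerovalent palladium inserts into the C–I bond of 11, and transmetalation followed by reductive elimination forms the C5–aryl bond with the geometry intact. The closest known reaction type is the hydrozirconation, zinc transmetalation and Negishi cross-coupling of terminal alkynes with aryl iodides. No ring is closed and no sp3 stereocentre is created; the only stereochemical element formed is the E alkene, fixed by the syn hydrometalation and the stereoretentive coupling. The step needs terminal regioselectivity and tolerance of the rest of the molecule: the steric difference between internal C4 and terminal C5 secures the first, and the silyl ethers and aryl methyl ethers are inert to the hydride while C1 and C2 carry no hydrogen that is acidic under these conditions.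

Step 6
Reactants: 14 bis-TBS E-alkene
Product: 15 (2R,4E)-2-[(S)-(tert-butyldimethylsilyloxy)(3,4-dimethoxyphenyl)methyl]-5-(4-methoxyphenyl)pent-4-en-1-ol
Conditions: HF·pyridine, pyridine, THF, 0 °C
Reagents that add atoms: none
Why: Pyridine-buffered HF·pyridine is a standard selective desilylation that should cleave the unhindered primary TBS ether well before the hindered benzylic secondary one, and the buffering avoids ionisation at the electron-rich benzylic position.

Step 7
Reactants: 16 crotonaldehyde ((E)-but-2-enal)
Product: 17 (Z)-2-iodobut-2-enal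
Conditions: I2, K2CO3, DMAP (0.2 equiv), THF/H2O 1:1, rt
Reagents that add atoms: iodine, II
Why: Amine-catalysed α-iodination of an enal (conjugate addition of DMAP, iodination of the enolate, elimination of DMAP) should return the alkene with the methyl group trans to the formyl group, which is the Z iodide.

Step 8
Reactants: 17 (Z)-2-iodobut-2-enal
Product: 18 (Z)-2-iodobut-2-en-1-ol
Conditions: NaBH4, MeOH, 0 °C
Reagents that add atoms: none
Why: Borohydride 1,2-reduction of the aldehyde is fast at 0 °C and should not affect the vinyl iodide or the alkene geometry.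

Step 9
Reactants: 18 (Z)-2-iodobut-2-en-1-ol
Product: 19 tert-butyl{[(Z)-2-iodobut-2-en-1-yl]oxy}dimethylsilane
Conditions: TBSCl, imidazole, CH2Cl2, rt
Reagents that add atoms: tert-butyldimethylsilyl chloride, CC(C)(C)[Si](C)(C)Cl
Why: Imidazole-promoted silylation of an unhindered primary allylic alcohol is routine and masks the hydroxyl for the organolithium step.

Step 10
Reactants: 19 tert-butyl{[(Z)-2-iodobut-2-en-1-yl]oxy}dimethylsilane
Product: 22 (Z)-2-[(tert-butyldimethylsilyloxy)methyl]but-2-enoic acid, via vinyllithium 20 (not isolated), via lithium carboxylate 21 (not isolated)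
Conditions: t-BuLi (2.1 equiv), Et2O, −78 °C; CO2 (dry gas), −78 °C; 1 M HCl to pH 3, 0 °C
Reagents that add atoms: carbon dioxide, O=C=O
Why: Iodine–lithium exchange and carboxylation of the alkenyllithium both proceed with retention at −78 °C, so the carboxyl group should end cis to the methyl group (Z acid), and the immediate CO2 quench leaves little time for silyl migration from oxygen to carbon.

Step 11
Reactants: 22 (Z)-2-[(tert-butyldimethylsilyloxy)methyl]but-2-enoic acid; 15 core primary alcohol
Product: 24 [(2R,4E)-2-[(S)-(tert-butyldimethylsilyloxy)(3,4-dimethoxyphenyl)methyl]-5-(4-methoxyphenyl)pent-4-en-1-yl] (Z)-2-[(tert-butyldimethylsilyloxy)methyl]but-2-enoate, via Yamaguchi mixed anhydride 23 (not isolated)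
Conditions: 2,4,6-Cl3C6H2COCl, Et3N, toluene, rt; then 15, DMAP (0.3 equiv), 0 °C → rt
Reagents that add atoms: none
Why: Yamaguchi esterification, in which the hindered aroyl half of the mixed anhydride directs the primary alcohol to the enoyl carbonyl, and low temperature with substoichiometric DMAP is chosen to limit Z-to-E isomerisation of the activated acid.

Step 12
Reactants: 24 bis-TBS ester
Product: 25 [(2R,4E)-2-[(S)-(3,4-dimethoxyphenyl)(hydroxy)methyl]-5-(4-methoxyphenyl)pent-4-en-1-yl] (Z)-2-(hydroxymethyl)but-2-enoate (CNP0280662.1)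
Conditions: Bu4NF, AcOH (1:1), THF, 0 °C → rt
Reagents that add atoms: none
Why: Acetic acid-buffered fluoride desilylation should free both the allylic primary and the benzylic secondary hydroxyl without generating alkoxide, which keeps the ester from migrating to the neighbouring secondary oxygen and keeps the Z enoate from isomerising.

**Compound list**

1 | pent-4-ynoic acid | C#CCCC(=O)O | starting material
2 | (S)-4-benzyloxazolidin-2-one | O=C1N[C@@H](Cc2ccccc2)CO1 | starting material
3 | pent-4-ynoic pivalic mixed anhydride | C#CCCC(=O)OC(=O)C(C)(C)C | intermediate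
4 | (S)-4-benzyl-3-(pent-4-ynoyl)oxazolidin-2-one | C#CCCC(=O)N1[C@@H](Cc2ccccc2)COC1=O | intermediate
5 | veratraldehyde (3,4-dimethoxybenzaldehyde) | COc1ccc(C=O)cc1OC | starting material
6 | dibutylboron Z-enolate of 4 (O–BBu2 cis to the propargylic CH2) | CCCCB(CCCC)O/C(=C\CC#C)N1[C@@H](Cc2ccccc2)COC1=O | intermediate
7 | dibutylboron aldolate of 8 | O=C1OC[C@H](Cc2ccccc2)N1C(=O)[C@@H](CC#C)[C@H](OB(CCCC)CCCC)c1ccc(OC)c(OC)c1 | intermediate
8 | (S)-4-benzyl-3-{(2S)-2-[(S)-(3,4-dimethoxyphenyl)(hydroxy)methyl]pent-4-ynoyl}oxazolidin-2-one | O=C1OC[C@H](Cc2ccccc2)N1C(=O)[C@@H](CC#C)[C@H](O)c1ccc(OC)c(OC)c1 | intermediate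
9 | (1S,2R)-1-(3,4-dimethoxyphenyl)-2-(prop-2-yn-1-yl)propane-1,3-diol | OC[C@@H](CC#C)[C@H](O)c1ccc(OC)c(OC)c1 | intermediate
10 | (1S,2R)-1,3-bis(tert-butyldimethylsilyloxy)-1-(3,4-dimethoxyphenyl)-2-(prop-2-yn-1-yl)propane | CC(C)(C)[Si](C)(C)OC[C@@H](CC#C)[C@H](O[Si](C)(C)C(C)(C)C)c1ccc(OC)c(OC)c1 | intermediate
11 | 4-iodoanisole | COc1ccc(I)cc1 | starting material
12 | E-alkenylzirconocene chloride from 10 (Cp2ZrCl on C5) | CC(C)(C)[Si](C)(C)OC[C@@H](C/C=C/[Zr](Cl)(C1C=CC=C1)C1C=CC=C1)[C@H](O[Si](C)(C)C(C)(C)C)c1ccc(OC)c(OC)c1 | intermediate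
13 | E-alkenylzinc chloride from 12 (ZnCl on C5) | CC(C)(C)[Si](C)(C)OC[C@@H](C/C=C/[Zn]Cl)[C@H](O[Si](C)(C)C(C)(C)C)c1ccc(OC)c(OC)c1 | intermediate
14 | (1S,2R,4E)-1-(tert-butyldimethylsilyloxy)-2-[(tert-butyldimethylsilyloxy)methyl]-1-(3,4-dimethoxyphenyl)-5-(4-methoxyphenyl)pent-4-ene | CC(C)(C)[Si](C)(C)OC[C@@H](C/C=C/c1ccc(OC)cc1)[C@H](O[Si](C)(C)C(C)(C)C)c1ccc(OC)c(OC)c1 | intermediate
15 | (2R,4E)-2-[(S)-(tert-butyldimethylsilyloxy)(3,4-dimethoxyphenyl)methyl]-5-(4-methoxyphenyl)pent-4-en-1-ol | OC[C@@H](C/C=C/c1ccc(OC)cc1)[C@H](O[Si](C)(C)C(C)(C)C)c1ccc(OC)c(OC)c1 | intermediate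
16 | crotonaldehyde ((E)-but-2-enal) | C/C=C/C=O | starting material
17 | (Z)-2-iodobut-2-enal | C/C=C(/C=O)I | intermediate
18 | (Z)-2-iodobut-2-en-1-ol | C/C=C(/CO)I | intermediate
19 | tert-butyl{[(Z)-2-iodobut-2-en-1-yl]oxy}dimethylsilane | C/C=C(/CO[Si](C)(C)C(C)(C)C)I | intermediate
20 | 1-(tert-butyldimethylsilyloxy)but-2-en-2-yllithium, Li cis to the methyl group | C/C=C(/CO[Si](C)(C)C(C)(C)C)[Li] | intermediate
21 | lithium (Z)-2-[(tert-butyldimethylsilyloxy)methyl]but-2-enoate | C/C=C(/CO[Si](C)(C)C(C)(C)C)C(=O)[O-].[Li+] | intermediate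
22 | (Z)-2-[(tert-butyldimethylsilyloxy)methyl]but-2-enoic acid | C/C=C(/CO[Si](C)(C)C(C)(C)C)C(=O)O | intermediate
23 | (Z)-2-[(tert-butyldimethylsilyloxy)methyl]but-2-enoic 2,4,6-trichlorobenzoic anhydride | C/C=C(/CO[Si](C)(C)C(C)(C)C)C(=O)OC(=O)c1c(Cl)cc(Cl)cc1Cl | intermediate
24 | [(2R,4E)-2-[(S)-(tert-butyldimethylsilyloxy)(3,4-dimethoxyphenyl)methyl]-5-(4-methoxyphenyl)pent-4-en-1-yl] (Z)-2-[(tert-butyldimethylsilyloxy)methyl]but-2-enoate | C/C=C(/CO[Si](C)(C)C(C)(C)C)C(=O)OC[C@@H](C/C=C/c1ccc(OC)cc1)[C@H](O[Si](C)(C)C(C)(C)C)c1ccc(OC)c(OC)c1 | intermediate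
25 | [(2R,4E)-2-[(S)-(3,4-dimethoxyphenyl)(hydroxy)methyl]-5-(4-methoxyphenyl)pent-4-en-1-yl] (Z)-2-(hydroxymethyl)but-2-enoate (CNP0280662.1) | C/C=C(/CO)C(=O)OC[C@@H](C/C=C/c1ccc(OC)cc1)[C@H](O)c1ccc(OC)c(OC)c1 | target

**Step count and risks**

Total steps: 12. Longest linear sequence: 8 steps (steps 1–6, 11, 12, from pent-4-ynoic acid). The acid branch is 4 steps (7–10) and joins at step 11.

Steps most likely to fail:

1. Step 11. The activated enoyl species may lose its Z geometry by reversible conjugate addition of DMAP or carboxylate, and the α-branched acyl group may react slowly. The fallback activates the alcohol instead of the acid. It sets out from 15 and 22: under Mitsunobu conditions (PPh3, DIAD, THF, 0 °C → rt) alcohol 15 is converted into the alkoxytriphenylphosphonium carboxylate ion pair F1. Its carboxylate then displaces triphenylphosphine oxide at the primary carbon, which is not a stereocentre, and the route is rejoined at 24. The acid never becomes an acyl electrophile, so the isomerisation pathway is closed.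

2. Step 10. The silyl group may migrate from oxygen to the lithiated carbon, or the alkenyllithium may be protonated or add a second time to the carboxylate, all of which erode the yield of acid. The fallback avoids organolithium chemistry and sets out from 19. Palladium-catalysed methoxycarbonylation (PdCl2(PPh3)2, CO 1 atm, MeOH, Et3N, DMF, 50 °C) should give methyl (Z)-2-[(tert-butyldimethylsilyloxy)methyl]but-2-enoate F2 with retention of geometry. Mild saponification (LiOH, THF/H2O, 0 °C) then gives lithium carboxylate 21, and acidification returns the route to 22.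

3. Step 5. The alkenylmetal species may be protonated by adventitious moisture before coupling, a second Zr–H addition may occur, or transmetalation to zinc and palladium may be slow with the electron-rich aryl iodide. The fallback keeps the C5–aryl disconnection but goes through an isolable alkenylboron compound and sets out from 10. Hydroboration with pinacolborane catalysed by Cp2Zr(H)Cl (Et3N, 60 °C) should give the (E)-alkenyl pinacol boronate F3, which can be purified. Suzuki–Miyaura coupling of F3 with 11 (Pd(dppf)Cl2, K3PO4, dioxane/H2O, 80 °C) rejoins the route at 14.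

**Further compounds**

F1 | step 11 | alkoxytriphenylphosphonium (Z)-2-[(tert-butyldimethylsilyloxy)methyl]but-2-enoate ion pair derived from 15 | C/C=C(/CO[Si](C)(C)C(C)(C)C)C(=O)[O-].c1ccc(cc1)[P+](c1ccccc1)(c1ccccc1)OC[C@@H](C/C=C/c1ccc(OC)cc1)[C@H](O[Si](C)(C)C(C)(C)C)c1ccc(OC)c(OC)c1
F2 | step 10 | methyl (Z)-2-[(tert-butyldimethylsilyloxy)methyl]but-2-enoate | C/C=C(/CO[Si](C)(C)C(C)(C)C)C(=O)OC
F3 | step 5 | (E)-alkenyl pinacol boronate of the bis-TBS core (Bpin on C5) | CC(C)(C)[Si](C)(C)OC[C@@H](C/C=C/B1OC(C)(C)C(C)(C)O1)[C@H](O[Si](C)(C)C(C)(C)C)c1ccc(OC)c(OC)c1
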